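Target ⇐ C2-CH(CH2OH)2 diol, the masked C(=CH2)–CHO unit, unmasked last by monotosylation, oxidation and E1cB loss of tosylate; the tiglate and the acetate are ordinary acylations.
C5 side chain ⇐ bromination para to O1, Stille introduction of acetyl, and asymmetric transfer hydrogenation to the (R)-carbinol.
cis-(2S,3S) C2/C3 ⇐ racemic 2-substituted benzofuran-3(2H)-one by asymmetric transfer hydrogenation with dynamic kinetic resolution; C3 is held one oxidation level high through the key step.
Benzofuranone ⇐ benzyne + racemic α-hydroxy ester: one aryne annulation makes O1–C7a and C3a–C3 and closes the furan ring, the only ring formed in the route (the benzene ring is bought as the aryne precursor); the ester comes from 1,3-bis(silyloxy)acetone by olefination and hydration.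
Enabling feature: O1 and C3 stand on the adjacent carbons C7a and C3a of the benzene ring, and C3 is an oxygenated carbon two atoms from O1, so O1–C2–C3 is an α-hydroxy ester; C4, C6 and C7 carry only H and C5 lies para to O1, so symmetrical benzyne serves and C5 is functionalised afterwards.

Key step: step 3

Remark: 1,3-bis[(tert-butyldimethylsilyl)oxy]propan-2-one is taken as purchasable (otherwise one silylation from dihydroxyacetone dimer); 4, 5, 8 and 9 are racemic by design, and 19 and 20 are mixtures of two epimers at a carbon that becomes sp2 in 21.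

Step 1
Reactants: 1 1,3-bis[(tert-butyldimethylsilyl)oxy]propan-2-one; 2 trimethyl phosphonoacetate
Product: 3 methyl 4-[(tert-butyldimethylsilyl)oxy]-3-{[(tert-butyldimethylsilyl)oxy]methyl}but-2-enoate
Conditions: NaH, THF, 0 °C to 25 °C
Reagents that add atoms: none
Why: Horner–Wadsworth–Emmons olefination of a ketone with a stabilised phosphonate anion; the two β-substituents are identical, so no alkene geometry arises.

Step 2
Reactants: 3 methyl 4-[(tert-butyldimethylsilyl)oxy]-3-{[(tert-butyldimethylsilyl)oxy]methyl}but-2-enoate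
Product: 5 methyl 4-[(tert-butyldimethylsilyl)oxy]-3-{[(tert-butyldimethylsilyl)oxy]methyl}-2-hydroxybutanoate (racemic), via α-hydroperoxy ester 4 (not isolated)
Conditions: Mn(dpm)3 (cat., dpm = 2,2,6,6-tetramethylheptane-3,5-dionate), PhSiH3, O2 (1 atm), 2-propanol/CH2Cl2, 0 °C to 25 °C; then P(OEt)3
Reagents that add atoms: dioxygen (O=O)
Why: Mukaiyama-type manganese-catalysed hydration of an α,β-unsaturated ester, in which hydrogen-atom transfer to the β-carbon gives the ester-stabilised α-radical that is trapped by O2 and reduced to the α-hydroxy ester; the product is racemic, which is intended.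

Step 3
Reactants: 5 methyl 4-[(tert-butyldimethylsilyl)oxy]-3-{[(tert-butyldimethylsilyl)oxy]methyl}-2-hydroxybutanoate (racemic); 6 2-(trimethylsilyl)phenyl trifluoromethanesulfonate
Product: 9 2-{1,3-bis[(tert-butyldimethylsilyl)oxy]propan-2-yl}benzofuran-3(2H)-one (racemic), via benzyne 7 (not isolated), via aryl anion 8 (not isolated)
Conditions: CsF (3 equiv), MeCN, 25 °C, 6 added slowly
Reagents that add atoms: none
Why: Proposed new method: fluoride unmasks benzyne 7 from 6, the cesium alkoxide of 5 adds to it (O1–C7a bond), and the resulting ortho-alkoxyaryl anion 8 attacks the methyl ester five atoms away and expels methoxide (C3a–C3 bond), a formal [3+2] aryne annulation of an aliphatic α-hydroxy ester that has not been shown as such. The closest known reaction types are the aryne coupling–cyclisation of methyl salicylates to xanthones and the N-arylation/acylation annulations of arynes with amino esters. The furanone ring closes by 5-exo-trig acyl substitution, which should outrun protonation of the aryl anion. No stereocentre is controlled here: C2 of 9 comes from racemic 5 and is left enolisable on purpose, so that step 4 can set C2 and C3 together. The step needs O- and not C-attack on the aryne and ring closure in place of proton transfer; the hydroxyl is the only acidic site of 5 (no 1,3-dicarbonyl CH), the aryne is symmetrical so no regiochemical question arises, and the only carbonyl within reach of the carbanion is the ester that becomes C3.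

Step 4
Reactants: 9 2-{1,3-bis[(tert-butyldimethylsilyl)oxy]propan-2-yl}benzofuran-3(2H)-one (racemic)
Product: 10 (2S,3S)-2-{1,3-bis[(tert-butyldimethylsilyl)oxy]propan-2-yl}-2,3-dihydrobenzofuran-3-ol (2,3-cis)
Conditions: RuCl[(R,R)-TsDPEN](p-cymene) (cat.), HCO2H/Et3N (1:1), EtOAc, 40 °C
Reagents that add atoms: none
Why: Noyori–Ikariya asymmetric transfer hydrogenation under dynamic kinetic resolution, a known reaction type for α-substituted benzo-fused cyclic ketones: C2 racemises through the enol (a 3-hydroxybenzofuran) in the amine medium, the (R,R) catalyst delivers hydride to the carbonyl face that gives (3S) (the same spatial sense as (R)-1-indanol from 1-indanone), and hydride enters anti to the C2 substituent, so the fast-reacting enantiomer should give the 2,3-cis (2S,3S) alcohol.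

Step 5
Reactants: 10 (2S,3S)-2-{1,3-bis[(tert-butyldimethylsilyl)oxy]propan-2-yl}-2,3-dihydrobenzofuran-3-ol
Product: 11 (2S,3S)-2-{1,3-bis[(tert-butyldimethylsilyl)oxy]propan-2-yl}-2,3-dihydrobenzofuran-3-yl acetate
Conditions: Ac2O, pyridine, DMAP (cat.), CH2Cl2, 0 °C to 25 °C
Reagents that add atoms: acetic anhydride (CC(=O)OC(C)=O)
Why: DMAP-catalysed O-acylation of the secondary benzylic alcohol under basic conditions, which leaves both stereocentres untouched and avoids the acid that would dehydrate the alcohol to a benzofuran.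

Step 6
Reactants: 11 (2S,3S)-2-{1,3-bis[(tert-butyldimethylsilyl)oxy]propan-2-yl}-2,3-dihydrobenzofuran-3-yl acetate
Product: 12 (2S,3S)-5-bromo-2-{1,3-bis[(tert-butyldimethylsilyl)oxy]propan-2-yl}-2,3-dihydrobenzofuran-3-yl acetate
Conditions: NBS, MeCN, 0 °C to 25 °C, dark
Reagents that add atoms: N-bromosuccinimide (O=C1CCC(=O)N1Br)
Why: Electrophilic aromatic bromination of an aryl alkyl ether in acetonitrile goes para to O1, that is at C5 as in 2,3-dihydrobenzofuran itself, and the ionic conditions leave the benzylic acetate and the silyl ethers alone.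

Step 7
Reactants: 12 (2S,3S)-5-bromo-2-{1,3-bis[(tert-butyldimethylsilyl)oxy]propan-2-yl}-2,3-dihydrobenzofuran-3-yl acetate
Product: 14 (2S,3S)-5-acetyl-2-{1,3-bis[(tert-butyldimethylsilyl)oxy]propan-2-yl}-2,3-dihydrobenzofuran-3-yl acetate, via enol ether 13 (not isolated)
Conditions: tributyl(1-ethoxyvinyl)stannane, Pd(PPh3)4 (cat.), toluene, 90 °C; then aq. HCl (0.5 mol/L), THF, 0 °C
Reagents that add atoms: tributyl(1-ethoxyvinyl)stannane (CCCC[Sn](CCCC)(CCCC)C(=C)OCC); water (O)
Why: Stille coupling of the aryl bromide with the α-alkoxyvinylstannane gives enol ether 13, whose fast hydrolysis in cold dilute acid unmasks the methyl ketone while the silyl ethers and the benzylic acetate should survive.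

Step 8
Reactants: 14 (2S,3S)-5-acetyl-2-{1,3-bis[(tert-butyldimethylsilyl)oxy]propan-2-yl}-2,3-dihydrobenzofuran-3-yl acetate
Product: 15 (2S,3S)-2-{1,3-bis[(tert-butyldimethylsilyl)oxy]propan-2-yl}-5-[(1R)-1-hydroxyethyl]-2,3-dihydrobenzofuran-3-yl acetate
Conditions: RuCl[(R,R)-TsDPEN](p-cymene) (cat.), HCO2H/Et3N (1:1), CH2Cl2, 25 °C
Reagents that add atoms: none
Why: The same Noyori–Ikariya transfer hydrogenation reduces the aryl methyl ketone under catalyst control, the (R,R) complex giving the (R)-1-arylethanol as it does with acetophenone, and the amine-rich formate medium spares the acetate and the acid-labile benzylic positions.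

Step 9
Reactants: 15 (2S,3S)-2-{1,3-bis[(tert-butyldimethylsilyl)oxy]propan-2-yl}-5-[(1R)-1-hydroxyethyl]-2,3-dihydrobenzofuran-3-yl acetate; 16 tiglic acid, (2E)-2-methylbut-2-enoic acid
Product: 17 (1R)-1-[(2S,3S)-3-acetoxy-2-{1,3-bis[(tert-butyldimethylsilyl)oxy]propan-2-yl}-2,3-dihydrobenzofuran-5-yl]ethyl (2E)-2-methylbut-2-enoate
Conditions: N,N'-dicyclohexylcarbodiimide, DMAP (cat.), CH2Cl2, 0 °C to 25 °C
Reagents that add atoms: none
Why: Steglich esterification acylates the secondary benzylic alcohol at oxygen, so the (R) centre is untouched, and the carbodiimide method avoids the deconjugation that acid chloride/amine conditions can cause with tiglic acid.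

Step 10
Reactants: 17 (1R)-1-[(2S,3S)-3-acetoxy-2-{1,3-bis[(tert-butyldimethylsilyl)oxy]propan-2-yl}-2,3-dihydrobenzofuran-5-yl]ethyl (2E)-2-methylbut-2-enoate
Product: 18 (1R)-1-[(2S,3S)-3-acetoxy-2-(1,3-dihydroxypropan-2-yl)-2,3-dihydrobenzofuran-5-yl]ethyl (2E)-2-methylbut-2-enoate
Conditions: TBAF, AcOH, THF, 0 °C to 25 °C
Reagents that add atoms: none
Why: Fluoride cleavage of the two primary silyl ethers, buffered with acetic acid so that neither acyl migration nor ionisation of the two benzylic esters is provoked.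

Step 11
Reactants: 18 (1R)-1-[(2S,3S)-3-acetoxy-2-(1,3-dihydroxypropan-2-yl)-2,3-dihydrobenzofuran-5-yl]ethyl (2E)-2-methylbut-2-enoate
Product: 19 (1R)-1-[(2S,3S)-3-acetoxy-2-{1-hydroxy-3-[(4-methylphenyl)sulfonyloxy]propan-2-yl}-2,3-dihydrobenzofuran-5-yl]ethyl (2E)-2-methylbut-2-enoate (two epimers at the branch carbon)
Conditions: TsCl (1 equiv), Ag2O, KI (cat.), CH2Cl2, 0 °C
Reagents that add atoms: p-toluenesulfonyl chloride (Cc1ccc(S(=O)(=O)Cl)cc1)
Why: Silver-oxide-mediated monotosylation of a symmetrical diol, a known protocol under neutral conditions in which the monotosylate reacts much more slowly than the diol; the new stereocentre is irrelevant because that carbon becomes sp2 in step 12.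

Step 12
Reactants: 19 (1R)-1-[(2S,3S)-3-acetoxy-2-{1-hydroxy-3-[(4-methylphenyl)sulfonyloxy]propan-2-yl}-2,3-dihydrobenzofuran-5-yl]ethyl (2E)-2-methylbut-2-enoate
Product: 21 (1R)-1-[(2S,3S)-3-acetoxy-2-(3-oxoprop-1-en-2-yl)-2,3-dihydrobenzofuran-5-yl]ethyl (2E)-2-methylbut-2-enoate (CNP0294391.6), via tosyloxy aldehyde 20 (not isolated)
Conditions: Dess–Martin periodinane, pyridine, CH2Cl2, 0 °C; then Et3N, 0 °C
Reagents that add atoms: none
Why: Dess–Martin oxidation of the remaining primary alcohol gives β-tosyloxy aldehyde 20, which on addition of triethylamine loses toluenesulfonate by E1cB elimination (sulfonate is a far better leaving group than the aryloxide at C2, so the furan ring stays closed) to give the 2-substituted acrolein.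

Compound list
1 | 1,3-bis[(tert-butyldimethylsilyl)oxy]propan-2-one | CC(C)(C)[Si](C)(C)OCC(=O)CO[Si](C)(C)C(C)(C)C | starting material
2 | trimethyl phosphonoacetate | COC(=O)CP(=O)(OC)OC | starting material
3 | methyl 4-[(tert-butyldimethylsilyl)oxy]-3-{[(tert-butyldimethylsilyl)oxy]methyl}but-2-enoate | COC(=O)C=C(CO[Si](C)(C)C(C)(C)C)CO[Si](C)(C)C(C)(C)C | intermediate
4 | methyl 4-[(tert-butyldimethylsilyl)oxy]-3-{[(tert-butyldimethylsilyl)oxy]methyl}-2-hydroperoxybutanoate (racemic, not isolated) | COC(=O)C(OO)C(CO[Si](C)(C)C(C)(C)C)CO[Si](C)(C)C(C)(C)C | intermediate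
5 | methyl 4-[(tert-butyldimethylsilyl)oxy]-3-{[(tert-butyldimethylsilyl)oxy]methyl}-2-hydroxybutanoate (racemic) | COC(=O)C(O)C(CO[Si](C)(C)C(C)(C)C)CO[Si](C)(C)C(C)(C)C | intermediate
6 | 2-(trimethylsilyl)phenyl trifluoromethanesulfonate | C[Si](C)(C)c1ccccc1OS(=O)(=O)C(F)(F)F | starting material
7 | benzyne (1,2-didehydrobenzene, not isolated) | C1=CC#CC=C1 | intermediate
8 | ortho-cesiated aryl ether of 5 (aryl anion, racemic, not isolated) | COC(=O)C(Oc1ccccc1[Cs])C(CO[Si](C)(C)C(C)(C)C)CO[Si](C)(C)C(C)(C)C | intermediate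
9 | 2-{1,3-bis[(tert-butyldimethylsilyl)oxy]propan-2-yl}benzofuran-3(2H)-one (racemic) | O=C1c2ccccc2OC1C(CO[Si](C)(C)C(C)(C)C)CO[Si](C)(C)C(C)(C)C | intermediate
10 | (2S,3S)-2-{1,3-bis[(tert-butyldimethylsilyl)oxy]propan-2-yl}-2,3-dihydrobenzofuran-3-ol | CC(C)(C)[Si](C)(C)OCC(CO[Si](C)(C)C(C)(C)C)[C@@H]1Oc2ccccc2[C@@H]1O | intermediate
11 | (2S,3S)-2-{1,3-bis[(tert-butyldimethylsilyl)oxy]propan-2-yl}-2,3-dihydrobenzofuran-3-yl acetate | CC(C)(C)[Si](C)(C)OCC(CO[Si](C)(C)C(C)(C)C)[C@@H]1Oc2ccccc2[C@@H]1OC(C)=O | intermediate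
12 | (2S,3S)-5-bromo-2-{1,3-bis[(tert-butyldimethylsilyl)oxy]propan-2-yl}-2,3-dihydrobenzofuran-3-yl acetate | CC(C)(C)[Si](C)(C)OCC(CO[Si](C)(C)C(C)(C)C)[C@@H]1Oc2ccc(Br)cc2[C@@H]1OC(C)=O | intermediate
13 | (2S,3S)-2-{1,3-bis[(tert-butyldimethylsilyl)oxy]propan-2-yl}-5-(1-ethoxyvinyl)-2,3-dihydrobenzofuran-3-yl acetate (not isolated) | CC(C)(C)[Si](C)(C)OCC(CO[Si](C)(C)C(C)(C)C)[C@@H]1Oc2ccc(C(=C)OCC)cc2[C@@H]1OC(C)=O | intermediate
14 | (2S,3S)-5-acetyl-2-{1,3-bis[(tert-butyldimethylsilyl)oxy]propan-2-yl}-2,3-dihydrobenzofuran-3-yl acetate | CC(C)(C)[Si](C)(C)OCC(CO[Si](C)(C)C(C)(C)C)[C@@H]1Oc2ccc(C(C)=O)cc2[C@@H]1OC(C)=O | intermediate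
15 | (2S,3S)-2-{1,3-bis[(tert-butyldimethylsilyl)oxy]propan-2-yl}-5-[(1R)-1-hydroxyethyl]-2,3-dihydrobenzofuran-3-yl acetate | CC(C)(C)[Si](C)(C)OCC(CO[Si](C)(C)C(C)(C)C)[C@@H]1Oc2ccc([C@@H](C)O)cc2[C@@H]1OC(C)=O | intermediate
16 | tiglic acid, (2E)-2-methylbut-2-enoic acid | C/C=C(\C)C(=O)O | starting material
17 | (1R)-1-[(2S,3S)-3-acetoxy-2-{1,3-bis[(tert-butyldimethylsilyl)oxy]propan-2-yl}-2,3-dihydrobenzofuran-5-yl]ethyl (2E)-2-methylbut-2-enoate | CC(C)(C)[Si](C)(C)OCC(CO[Si](C)(C)C(C)(C)C)[C@@H]1Oc2ccc([C@@H](C)OC(=O)/C(C)=C/C)cc2[C@@H]1OC(C)=O | intermediate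
18 | (1R)-1-[(2S,3S)-3-acetoxy-2-(1,3-dihydroxypropan-2-yl)-2,3-dihydrobenzofuran-5-yl]ethyl (2E)-2-methylbut-2-enoate | OCC(CO)[C@@H]1Oc2ccc([C@@H](C)OC(=O)/C(C)=C/C)cc2[C@@H]1OC(C)=O | intermediate
19 | (1R)-1-[(2S,3S)-3-acetoxy-2-{1-hydroxy-3-[(4-methylphenyl)sulfonyloxy]propan-2-yl}-2,3-dihydrobenzofuran-5-yl]ethyl (2E)-2-methylbut-2-enoate (two epimers at the branch carbon) | Cc1ccc(S(=O)(=O)OCC(CO)[C@@H]2Oc3ccc([C@@H](C)OC(=O)/C(C)=C/C)cc3[C@@H]2OC(C)=O)cc1 | intermediate
20 | (1R)-1-[(2S,3S)-3-acetoxy-2-{1-[(4-methylphenyl)sulfonyloxy]-3-oxopropan-2-yl}-2,3-dihydrobenzofuran-5-yl]ethyl (2E)-2-methylbut-2-enoate (two epimers, not isolated) | Cc1ccc(S(=O)(=O)OCC(C=O)[C@@H]2Oc3ccc([C@@H](C)OC(=O)/C(C)=C/C)cc3[C@@H]2OC(C)=O)cc1 | intermediate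
21 | (1R)-1-[(2S,3S)-3-acetoxy-2-(3-oxoprop-1-en-2-yl)-2,3-dihydrobenzofuran-5-yl]ethyl (2E)-2-methylbut-2-enoate | C=C(C=O)[C@@H]1Oc2ccc([C@@H](C)OC(=O)/C(C)=C/C)cc2[C@@H]1OC(C)=O | target

Total step count: 12. Longest linear sequence: 12 steps (from 1 to 21).

Steps most likely to fail

Step 3 (bears the label). The aryl anion may be protonated before it reaches the ester, leaving a simple O-aryl ether. A silyl group may migrate to the secondary alkoxide before arylation. The enolisable product may be arylated again by benzyne. The fallback uses known chemistry and sets out from 5. Mitsunobu etherification of 5 with 2-bromophenol (PPh3, DIAD, THF) should give methyl 2-(2-bromophenoxy)-4-[(tert-butyldimethylsilyl)oxy]-3-{[(tert-butyldimethylsilyl)oxy]methyl}butanoate F1. Bromine–lithium exchange with n-BuLi in THF at −100 °C, followed by Parham-type cycloacylation of the aryllithium onto the methyl ester, should then close the furanone ring and come back to the route at 9.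

Step 4. Racemisation at C2 may be too slow beside reduction for this bulky 2-substituent, so that the dynamic resolution is incomplete, or the benzylic alcohol may dehydrate to a benzofuran in the formate medium. The fallback sets out from 9. Reduction with LiBH(s-Bu)3 in THF at −78 °C, with hydride anti to the C2 substituent, should give the racemic cis-2-{1,3-bis[(tert-butyldimethylsilyl)oxy]propan-2-yl}-2,3-dihydrobenzofuran-3-ol F2. Esterification with (S)-O-acetylmandelic acid (N,N'-dicyclohexylcarbodiimide, DMAP) should give the (S)-O-acetylmandelate of the (2S,3S) alcohol F3 and the (S)-O-acetylmandelate of the (2R,3R) alcohol F4, which are separated by chromatography or crystallisation. Hydrolysis of F3 with LiOH in THF/water should come back to the route at 10.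

Step 11. Sulfonylation may run on to the bis-tosylate, or mono-selectivity may be poor, so that material is lost just before the end. The fallback sets out from 18 and makes the mono-functionalisation structural instead of statistical. Trimethyl orthoacetate with catalytic pyridinium p-toluenesulfonate in CH2Cl2 should give the cyclic orthoacetate (2-methoxy-2-methyl-1,3-dioxan-5-yl compound) F5. Water should open it to the monoacetate F6. Dess–Martin oxidation should give the β-acetoxy aldehyde F7, from which DBU at 0 °C eliminates acetic acid, and the sequence comes back to the route at 21.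

Further compounds
F1 | step 3 | methyl 2-(2-bromophenoxy)-4-[(tert-butyldimethylsilyl)oxy]-3-{[(tert-butyldimethylsilyl)oxy]methyl}butanoate (racemic) | COC(=O)C(Oc1ccccc1Br)C(CO[Si](C)(C)C(C)(C)C)CO[Si](C)(C)C(C)(C)C
F2 | step 4 | racemic cis-2-{1,3-bis[(tert-butyldimethylsilyl)oxy]propan-2-yl}-2,3-dihydrobenzofuran-3-ol (both enantiomers) | CC(C)(C)[Si](C)(C)OCC(CO[Si](C)(C)C(C)(C)C)[C@@H]1Oc2ccccc2[C@@H]1O.CC(C)(C)[Si](C)(C)OCC(CO[Si](C)(C)C(C)(C)C)[C@H]1Oc2ccccc2[C@H]1O
F3 | step 4 | (2S,3S)-2-{1,3-bis[(tert-butyldimethylsilyl)oxy]propan-2-yl}-2,3-dihydrobenzofuran-3-yl (2S)-2-acetoxy-2-phenylacetate | CC(C)(C)[Si](C)(C)OCC(CO[Si](C)(C)C(C)(C)C)[C@@H]1Oc2ccccc2[C@@H]1OC(=O)[C@@H](OC(C)=O)c1ccccc1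
F4 | step 4 | (2R,3R)-2-{1,3-bis[(tert-butyldimethylsilyl)oxy]propan-2-yl}-2,3-dihydrobenzofuran-3-yl (2S)-2-acetoxy-2-phenylacetate | CC(C)(C)[Si](C)(C)OCC(CO[Si](C)(C)C(C)(C)C)[C@H]1Oc2ccccc2[C@H]1OC(=O)[C@@H](OC(C)=O)c1ccccc1
F5 | step 11 | (1R)-1-[(2S,3S)-3-acetoxy-2-(2-methoxy-2-methyl-1,3-dioxan-5-yl)-2,3-dihydrobenzofuran-5-yl]ethyl (2E)-2-methylbut-2-enoate | COC1(C)OCC(CO1)[C@@H]1Oc2ccc([C@@H](C)OC(=O)/C(C)=C/C)cc2[C@@H]1OC(C)=O
F6 | step 11 | (1R)-1-[(2S,3S)-3-acetoxy-2-(1-acetoxy-3-hydroxypropan-2-yl)-2,3-dihydrobenzofuran-5-yl]ethyl (2E)-2-methylbut-2-enoate (two epimers) | CC(=O)OCC(CO)[C@@H]1Oc2ccc([C@@H](C)OC(=O)/C(C)=C/C)cc2[C@@H]1OC(C)=O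
F7 | step 11 | (1R)-1-[(2S,3S)-3-acetoxy-2-(1-acetoxy-3-oxopropan-2-yl)-2,3-dihydrobenzofuran-5-yl]ethyl (2E)-2-methylbut-2-enoate (two epimers) | CC(=O)OCC(C=O)[C@@H]1Oc2ccc([C@@H](C)OC(=O)/C(C)=C/C)cc2[C@@H]1OC(C)=O
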